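Ring B is built from open-chain pieces: a photochemical Wolff rearrangement–benzannulation joins diazo keto ester 6 and silyl ynol ether 11, forging C1–C6, C1–C2, C3–C4 and C4–C5 in one operation. It exploits the pattern of ring B, where the meta oxygens O-2 and O-4 sit beside the C1 carboxyl and the C6 pentyl group: the ketene oxygen emerges as the free O-4 phenol and the alkyne oxygen as silylated O-2, so the depside ester can be placed on O-4 alone. Precursor 6 is a benzyl 2-diazo-3-oxo ester bearing a 1-pentylvinyl ketone arm. Ketal-masked ring A acid 21 is then attached and the masks are removed.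

Key step: step 5

Remark: the target has no stereocentre; 5 and 13 are formed as racemates and their stereocentres are erased in steps 3 and 5; 3, 16 and 17 are taken as purchasable.

Step 1
Reactants: 1 heptanal
Product: 2 2-methylideneheptanal
Conditions: 37% aq. CH2O, pyrrolidine (10 mol%), EtCO2H (10 mol%), i-PrOH, 45 °C
Reagents that add atoms: formaldehyde, C=O
Why: Amine-catalysed Mannich condensation with formaldehyde followed by elimination of the amine (α-methylenation of an aldehyde) installs the methylidene carbon that becomes C5 of ring B, and the α-branched enal cannot react a second time.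

Step 2
Reactants: 2 2-methylideneheptanal; 3 benzyl diazoacetate
Product: 5 benzyl 2-diazo-3-hydroxy-4-methylidenenonanoate (racemic), via lithiated benzyl diazoacetate 4 (not isolated)
Conditions: 3, LiN(iPr)2, THF, −78 °C; then 2, −78 °C; AcOH quench
Reagents that add atoms: none
Why: Aldol-type 1,2-addition of the lithiated diazoacetate to the aldehyde is fast at −78 °C and should outrun conjugate addition or dipolar cycloaddition to the alkene; the carbinol stereocentre is formed without control (racemate) and is erased in step 3.

Step 3
Reactants: 5 benzyl 2-diazo-3-hydroxy-4-methylidenenonanoate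
Product: 6 benzyl 2-diazo-4-methylidene-3-oxononanoate
Conditions: Dess–Martin periodinane, CH2Cl2, 0 °C to rt
Reagents that add atoms: none
Why: Dess–Martin oxidation converts the α-diazo-β-hydroxy ester into the diazo keto ester under near-neutral conditions that spare the diazo group and the alkene, and reaching 6 at this oxidation level means that an enone never coexists with an acidic 3-oxo ester methylene, which would self-condense by Michael addition.

Step 4
Reactants: 7 acetylene; 8 triisopropylsilyl trifluoromethanesulfonate
Product: 11 (triisopropylsilyloxy)acetylene, via lithium acetylide 9 (not isolated), via lithium ethynolate 10 (not isolated)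
Conditions: 7 (excess), n-BuLi, THF, −78 °C; LiOOtBu (from t-BuOOH and LiN(SiMe3)2), −78 to −20 °C; 8, −78 to 0 °C
Reagents that add atoms: tert-butyl hydroperoxide (as its lithium salt), CC(C)(C)OO
Why: Electrophilic oxygenation of a lithium acetylide by the oxenoid LiOOtBu gives the ynolate, which the bulky silyl triflate should capture on oxygen (the known route to siloxyalkynes, here applied to the parent acetylide), and an amine-free acetylide kept cold under excess acetylene avoids both N-silylation and disproportionation to Li2C2.

Step 5
Reactants: 6 benzyl 2-diazo-4-methylidene-3-oxononanoate; 11 (triisopropylsilyloxy)acetylene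
Product: 15 benzyl 4-hydroxy-6-pentyl-2-(triisopropylsilyloxy)benzoate, via vinylketene 12 (not isolated), via cyclobutenone 13 (not isolated), via dienylketene 14 (not isolated)
Conditions: 11 (2.5 equiv), hν (300 nm), degassed ClCH2CH2Cl, rt; then 80 °C
Reagents that add atoms: none
Why: Proposed new method: light expels N2 from 6 with a 1,2-shift of the hept-1-en-2-yl group from the ketone carbon to the diazo carbon (Wolff rearrangement, new C1–C6 bond), giving vinylketene 12, whose ketene carbon also bears the benzyl ester. The unsubstituted, nucleophilic carbon of ynol ether 11 attacks the ketene carbonyl carbon and the enolate–ketenium pair collapses to cyclobutenone 13, a net (2+2) cycloaddition that forms C3–C4 and C1–C2. Ring B then closes by electrocyclisation: conrotatory 4π opening of 13 gives dienylketene 14 and a 6π closure between the ketene carbon and the methylidene carbon forms C4–C5, after which the cyclohexadienone tautomerises to the phenol; no stereocentre is created. The closest known reaction type is the Danheiser benzannulation of α,β-unsaturated α'-diazo ketones with siloxyalkynes under photochemical Wolff conditions, which has not been shown for a vinylketene carrying an ester on the ketene carbon. Regioselectivity of the ketene–alkyne union is needed and is secured by the polarisation of the ynol ether, so that the ketene oxygen becomes the free O-4 and the alkyne oxygen the silylated O-2 beside the ester. Chemoselectivity against hetero-(4+2) capture through the ester carbonyl is also needed and rests on the weak heterodiene character of an ester C=O, on the bulk of the Si(iPr)3 group near that oxygen and on the reversibility of the ring opening of 13, which lets only the isomer of 14 with the alkenyl group cis to the ketenyl arm drain irreversibly to the arene.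

Step 6
Reactants: 16 methyl 2,4-dimethoxy-6-methylbenzoate; 17 N-methoxy-N-methylbutanamide
Product: 19 methyl 2,4-dimethoxy-6-(2-oxopentyl)benzoate, via benzylic organolithium 18 (not isolated)
Conditions: 16, LiN(iPr)2, THF, −78 °C; then 17, −78 to −40 °C; AcOH quench
Reagents that add atoms: none
Why: Lateral lithiation of the ortho-toluate at the benzylic methyl group and acylation with the Weinreb amide, whose chelated tetrahedral adduct releases the ketone only on quenching, so that neither over-addition nor Claisen-type ring closure onto the ester should occur.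

Step 7
Reactants: 19 methyl 2,4-dimethoxy-6-(2-oxopentyl)benzoate
Product: 20 methyl 2,4-dimethoxy-6-[(2-propyl-1,3-dioxolan-2-yl)methyl]benzoate
Conditions: Me3SiOCH2CH2OSiMe3, Me3SiOTf (5 mol%), CH2Cl2, −78 to −20 °C; pyridine quench
Reagents that add atoms: 1,2-bis(trimethylsilyloxy)ethane, C[Si](C)(C)OCCO[Si](C)(C)C
Why: Noyori ketalisation under aprotic conditions at low temperature masks the ketone without the acid-and-heat exposure that would lactonise the keto ester, and the mask is required because an activated 2-(2-oxoalkyl)benzoic acid would otherwise close through its enol oxygen to the isocoumarin in step 9.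

Step 8
Reactants: 20 methyl 2,4-dimethoxy-6-[(2-propyl-1,3-dioxolan-2-yl)methyl]benzoate
Product: 21 2,4-dimethoxy-6-[(2-propyl-1,3-dioxolan-2-yl)methyl]benzoic acid
Conditions: KOH, DMSO/H2O, 90 °C; then cold 1 M HCl to pH 4
Reagents that add atoms: potassium hydroxide, [K+].[OH-]
Why: Saponification of the doubly ortho-substituted methyl ester needs forcing alkaline conditions, which the dioxolane and the aryl methyl ethers tolerate, and brief cold acidification to pH 4 should free the acid without hydrolysing the ketal.

Step 9
Reactants: 15 benzyl 4-hydroxy-6-pentyl-2-(triisopropylsilyloxy)benzoate; 21 2,4-dimethoxy-6-[(2-propyl-1,3-dioxolan-2-yl)methyl]benzoic acid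
Product: 22 benzyl 4-({2,4-dimethoxy-6-[(2-propyl-1,3-dioxolan-2-yl)methyl]benzoyl}oxy)-6-pentyl-2-(triisopropylsilyloxy)benzoate
Conditions: DCC, DMAP (30 mol%), CH2Cl2, 0 °C to rt
Reagents that add atoms: none
Why: Steglich esterification through the acylpyridinium ion should join the hindered acid to the only free hydroxyl of 15 (O-4), under neutral conditions that preserve the dioxolane, the silyl ether and the benzyl ester.

Step 10
Reactants: 22 benzyl 4-({2,4-dimethoxy-6-[(2-propyl-1,3-dioxolan-2-yl)methyl]benzoyl}oxy)-6-pentyl-2-(triisopropylsilyloxy)benzoate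
Product: 24 benzyl 4-{[2,4-dimethoxy-6-(2-oxopentyl)benzoyl]oxy}-2-hydroxy-6-pentylbenzoate, via desilylated ketal 23 (not isolated)
Conditions: Bu4NF, AcOH, THF, 0 °C; then 1 M aq. HCl, rt
Reagents that add atoms: water, O
Why: Acetic acid-buffered fluoride cleaves the aryl silyl ether without generating a free phenoxide that could transesterify the depside, and dilute aqueous acid should then hydrolyse the dioxolane to the ketone while the hindered, electron-rich aryl ester and the benzyl ester stay untouched.

Step 11
Reactants: 24 benzyl 4-{[2,4-dimethoxy-6-(2-oxopentyl)benzoyl]oxy}-2-hydroxy-6-pentylbenzoate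
Product: 25 4-{[2,4-dimethoxy-6-(2-oxopentyl)benzoyl]oxy}-2-hydroxy-6-pentylbenzoic acid (CNP0584180.0)
Conditions: H2 (1 atm), 10% Pd/C, EtOAc, rt
Reagents that add atoms: none
Why: Hydrogenolysis of the benzyl ester over palladium under neutral conditions should free the salicylic acid without touching the dialkyl ketone, the aryl ester or the methyl ethers, and needs only filtration for isolation.

Compound list
1 | heptanal | CCCCCCC=O | starting material
2 | 2-methylideneheptanal | CCCCCC(=C)C=O | intermediate
3 | benzyl diazoacetate | [N-]=[N+]=CC(=O)OCc1ccccc1 | starting material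
4 | lithiated benzyl diazoacetate (benzyl 2-diazo-2-lithioacetate) | [Li]C(=[N+]=[N-])C(=O)OCc1ccccc1 | intermediate (not isolated)
5 | benzyl 2-diazo-3-hydroxy-4-methylidenenonanoate (racemic) | CCCCCC(=C)C(O)C(=[N+]=[N-])C(=O)OCc1ccccc1 | intermediate
6 | benzyl 2-diazo-4-methylidene-3-oxononanoate | CCCCCC(=C)C(=O)C(=[N+]=[N-])C(=O)OCc1ccccc1 | intermediate
7 | acetylene | C#C | starting material
8 | triisopropylsilyl trifluoromethanesulfonate | CC(C)[Si](OS(=O)(=O)C(F)(F)F)(C(C)C)C(C)C | starting material
9 | lithium acetylide | [Li]C#C | intermediate (not isolated)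
10 | lithium ethynolate | [Li]OC#C | intermediate (not isolated)
11 | (triisopropylsilyloxy)acetylene | C#CO[Si](C(C)C)(C(C)C)C(C)C | intermediate
12 | benzyl 3-methylidene-2-(oxomethylidene)octanoate (vinylketene) | CCCCCC(=C)C(=C=O)C(=O)OCc1ccccc1 | intermediate (not isolated)
13 | benzyl 1-(hept-1-en-2-yl)-4-oxo-2-(triisopropylsilyloxy)cyclobut-2-ene-1-carboxylate (racemic) | CCCCCC(=C)C1(C(=O)OCc2ccccc2)C(=O)C=C1O[Si](C(C)C)(C(C)C)C(C)C | intermediate (not isolated)
14 | benzyl (2Z)-3-methylidene-2-[3-oxo-1-(triisopropylsilyloxy)prop-2-en-1-ylidene]octanoate (dienylketene, alkenyl group cis to the ketenyl arm) | CCCCCC(=C)/C(C(=O)OCc1ccccc1)=C(\C=C=O)O[Si](C(C)C)(C(C)C)C(C)C | intermediate (not isolated)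
15 | benzyl 4-hydroxy-6-pentyl-2-(triisopropylsilyloxy)benzoate | CCCCCc1cc(O)cc(O[Si](C(C)C)(C(C)C)C(C)C)c1C(=O)OCc1ccccc1 | intermediate
16 | methyl 2,4-dimethoxy-6-methylbenzoate | COC(=O)c1c(C)cc(OC)cc1OC | starting material
17 | N-methoxy-N-methylbutanamide | CCCC(=O)N(C)OC | starting material
18 | methyl 2-(lithiomethyl)-4,6-dimethoxybenzoate (benzylic organolithium) | [Li]Cc1cc(OC)cc(OC)c1C(=O)OC | intermediate (not isolated)
19 | methyl 2,4-dimethoxy-6-(2-oxopentyl)benzoate | CCCC(=O)Cc1cc(OC)cc(OC)c1C(=O)OC | intermediate
20 | methyl 2,4-dimethoxy-6-[(2-propyl-1,3-dioxolan-2-yl)methyl]benzoate | CCCC1(Cc2cc(OC)cc(OC)c2C(=O)OC)OCCO1 | intermediate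
21 | 2,4-dimethoxy-6-[(2-propyl-1,3-dioxolan-2-yl)methyl]benzoic acid | CCCC1(Cc2cc(OC)cc(OC)c2C(=O)O)OCCO1 | intermediate
22 | benzyl 4-({2,4-dimethoxy-6-[(2-propyl-1,3-dioxolan-2-yl)methyl]benzoyl}oxy)-6-pentyl-2-(triisopropylsilyloxy)benzoate | CCCCCc1cc(OC(=O)c2c(CC3(CCC)OCCO3)cc(OC)cc2OC)cc(O[Si](C(C)C)(C(C)C)C(C)C)c1C(=O)OCc1ccccc1 | intermediate
23 | benzyl 4-({2,4-dimethoxy-6-[(2-propyl-1,3-dioxolan-2-yl)methyl]benzoyl}oxy)-2-hydroxy-6-pentylbenzoate | CCCCCc1cc(OC(=O)c2c(CC3(CCC)OCCO3)cc(OC)cc2OC)cc(O)c1C(=O)OCc1ccccc1 | intermediate (not isolated)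
24 | benzyl 4-{[2,4-dimethoxy-6-(2-oxopentyl)benzoyl]oxy}-2-hydroxy-6-pentylbenzoate | CCCCCc1cc(OC(=O)c2c(CC(=O)CCC)cc(OC)cc2OC)cc(O)c1C(=O)OCc1ccccc1 | intermediate
25 | 4-{[2,4-dimethoxy-6-(2-oxopentyl)benzoyl]oxy}-2-hydroxy-6-pentylbenzoic acid | CCCCCc1cc(OC(=O)c2c(CC(=O)CCC)cc(OC)cc2OC)cc(O)c1C(=O)O | target

Total step count: 11. Longest linear sequence: 7 steps (steps 1, 2, 3, 5, 9, 10, 11); the ring A acid (steps 6–8) and the ynol ether (step 4) are convergent branches.

Steps most likely to fail

Step 5, the one step that carries the proposed new method, is the main risk. The ketene–ynol ether adduct may close through the ester carbonyl oxygen in a hetero-(4+2) sense instead of through carbon, the phenol being formed may trap unreacted ketene, and the cyclobutenone may not drain fully to the arene on heating. A product silylated on the other oxygen would be harmless, since fluoride would converge it on F2 below. The fallback uses known chemistry only; it sets out from acid 21 and comes back at 23. Commercial olivetol (5-pentylresorcinol) would be ortho-carboxylated with MeOMgOCO2Me in DMF at 120 °C (chelation-controlled Kolbe–Schmitt-type carboxylation) to olivetolic acid F1. Its carboxylate would be alkylated with BnBr and KHCO3 in DMF to benzyl 2,4-dihydroxy-6-pentylbenzoate F2. Carbodiimide coupling of F2 with 21 (DCC, catalytic DMAP) should acylate only the non-chelated O-4, because O-2 is locked in a hydrogen bond to the ester. This gives 23, which then passes through the aqueous acid stage of step 10 to 24.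

Step 4 is the second risk. The monolithium acetylide may disproportionate while the oxygenation is warmed, the unhindered ynolate may be silylated on carbon to a silylketene, and the volatile, proton-sensitive ynol ether may be lost on isolation. The fallback sets out from silyl triflate 8 and comes back at 11. Commercial ethynyltrimethylsilane would be lithiated with n-BuLi (an acetylide that cannot disproportionate), oxygenated with LiOOtBu and O-silylated with 8 to give trimethyl[(triisopropylsilyloxy)ethynyl]silane F3. MeLi·LiBr in Et2O should attack the unhindered SiMe3 group and not the shielded Si(iPr)3 group, releasing lithium (triisopropylsilyloxy)acetylide F4. Protonation of F4 with AcOH at −78 °C would return 11.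

Step 10 is the third risk. During acid unmasking, the hemiketal or enol of the emerging ketone may attack the neighbouring depside carbonyl and expel ring B as its phenol (lactonisation toward the isocoumarin), or the ketal hydrolysis may stall at conditions mild enough to spare the depside. The fallback replaces the ketal by a latent ketone that is revealed without aqueous acid; it sets out from ketone 19 and comes back at 24. Wittig methylenation of 19 (Ph3P=CH2 from Ph3PCH3Br and KOtBu, THF) would give methyl 2,4-dimethoxy-6-(2-methylidenepentyl)benzoate F5. Hydrolysis with KOH in aqueous EtOH would give 2,4-dimethoxy-6-(2-methylidenepentyl)benzoic acid F6, which has no carbonyl to lactonise on activation. Coupling of F6 with 15 (DCC, DMAP) would give benzyl 4-{[2,4-dimethoxy-6-(2-methylidenepentyl)benzoyl]oxy}-6-pentyl-2-(triisopropylsilyloxy)benzoate F7. Lemieux–Johnson cleavage (catalytic OsO4, NaIO4, 2,6-lutidine, dioxane/H2O) should convert the 1,1-disubstituted alkene into the ketone under near-neutral conditions, giving benzyl 4-{[2,4-dimethoxy-6-(2-oxopentyl)benzoyl]oxy}-6-pentyl-2-(triisopropylsilyloxy)benzoate F8. Bu4NF/AcOH in THF would then give 24.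

Further compounds
F1 | step 5 | olivetolic acid (2,4-dihydroxy-6-pentylbenzoic acid) | CCCCCc1cc(O)cc(O)c1C(=O)O
F2 | step 5 | benzyl 2,4-dihydroxy-6-pentylbenzoate | CCCCCc1cc(O)cc(O)c1C(=O)OCc1ccccc1
F3 | step 4 | trimethyl[(triisopropylsilyloxy)ethynyl]silane | C[Si](C)(C)C#CO[Si](C(C)C)(C(C)C)C(C)C
F4 | step 4 | lithium (triisopropylsilyloxy)acetylide | [Li]C#CO[Si](C(C)C)(C(C)C)C(C)C
F5 | step 10 | methyl 2,4-dimethoxy-6-(2-methylidenepentyl)benzoate | CCCC(=C)Cc1cc(OC)cc(OC)c1C(=O)OC
F6 | step 10 | 2,4-dimethoxy-6-(2-methylidenepentyl)benzoic acid | CCCC(=C)Cc1cc(OC)cc(OC)c1C(=O)O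
F7 | step 10 | benzyl 4-{[2,4-dimethoxy-6-(2-methylidenepentyl)benzoyl]oxy}-6-pentyl-2-(triisopropylsilyloxy)benzoate | CCCCCc1cc(OC(=O)c2c(CC(=C)CCC)cc(OC)cc2OC)cc(O[Si](C(C)C)(C(C)C)C(C)C)c1C(=O)OCc1ccccc1
F8 | step 10 | benzyl 4-{[2,4-dimethoxy-6-(2-oxopentyl)benzoyl]oxy}-6-pentyl-2-(triisopropylsilyloxy)benzoate | CCCCCc1cc(OC(=O)c2c(CC(=O)CCC)cc(OC)cc2OC)cc(O[Si](C(C)C)(C(C)C)C(C)C)c1C(=O)OCc1ccccc1
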